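## Retrosynthetic overview

1. The ten-membered ring is closed last, at C3a–C4. The butenolide β-carbon (normally an acceptor) is turned into a donor, a lactone homoenolate (d3) equivalent, as an allylindium made from a 3-(acyloxymethyl)butenolide through π-allylpalladium. It adds to the aldehyde carbon of a 1,2-ketoaldehyde; the same event moves the double bond out to the α-methylene group and sets C3a and C4.
2. The ketoaldehyde comes from a terminal vinyl group (dihydroxylation, IBX). The CH2OPiv arm comes from an α-bromobutenolide by Negishi coupling.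
3. The lactone ring is made first, as a butenolide, by a vinylogous Mukaiyama aldol of 3-bromo-2-silyloxyfuran with an α-silyloxy aldehyde; this sets C11a and C11.
4. The aldehyde comes from (S)-β-citronellene, which supplies C4–C11 and both methyl groups. C6 is from the chiral pool and C10 from a Sharpless epoxidation followed by hydride opening.
5. Ring order: five-membered lactone first, ten-membered carbocycle last, with desilylation in the same flask.

Assumption: locants in the comments are those of the target (cyclodeca[b]furan: O1, C2=O, C3=CH2, C3a, C4–OH, C5=O, C6–Me, C10(OH)Me, C11–ester, C11a); (S)-β-citronellene and 3-bromofuran-2(5H)-one are bought.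

## Route

Step 1
Reactants: 1 (3S)-3,7-dimethylocta-1,6-diene [(S)-β-citronellene]
Product: 2 (2E,6S)-2,6-dimethylocta-2,7-dien-1-ol
Conditions: SeO2 (0.3 equiv), t-BuOOH (3 equiv), salicylic acid (cat.), CH2Cl2, rt
Reagents that add atoms: tert-butyl hydroperoxide, CC(C)(C)OO
Why: Sharpless–Umbreit allylic oxidation (ene reaction, then [2,3]-shift) attacks only the trisubstituted alkene and its (E)-methyl group, leaving the vinyl group and the chiral-pool centre (future C6) untouched.

Step 2
Reactants: 2 (2E,6S)-2,6-dimethylocta-2,7-dien-1-ol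
Product: 3 [(2S,3S)-2-methyl-3-[(3S)-3-methylpent-4-en-1-yl]oxiran-2-yl]methanol
Conditions: Ti(OiPr)4 (10 mol%), L-(+)-diethyl tartrate (12 mol%), t-BuOOH, 4 Å MS, CH2Cl2, −20 °C
Reagents that add atoms: tert-butyl hydroperoxide, CC(C)(C)OO
Why: Katsuki–Sharpless asymmetric epoxidation of an (E)-2-methylallylic alcohol; L-(+)-tartrate gives the (2S,3S)-epoxide by reagent control, which fixes the future C10 centre, and the isolated vinyl group is inert.

Step 3
Reactants: 3 [(2S,3S)-2-methyl-3-[(3S)-3-methylpent-4-en-1-yl]oxiran-2-yl]methanol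
Product: 4 (2R,6S)-2,6-dimethyloct-7-ene-1,2-diol
Conditions: LiAlH4, THF, 0 °C → rt; Fieser work-up
Reagents that add atoms: none
Why: Reductive epoxide opening by SN2 hydride attack at the less hindered secondary carbon leaves the C–O bond at the quaternary carbon intact, giving the (R)-tertiary alcohol with retention.

Step 4
Reactants: 4 (2R,6S)-2,6-dimethyloct-7-ene-1,2-diol
Product: 5 (2R,6S)-2,6-dimethyloct-7-ene-1,2-diyl bis(triethylsilyl) ether
Conditions: Et3SiOTf (2.4 equiv), 2,6-lutidine, CH2Cl2, −78 → 0 °C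
Reagents that add atoms: triethylsilyl trifluoromethanesulfonate, CC[Si](CC)(CC)OS(=O)(=O)C(F)(F)F
Why: Exhaustive silylation with the silyl triflate caps both hydroxyls; the tertiary one must be a non-chelating silyl ether for the aldol in step 7.

Step 5
Reactants: 5 (2R,6S)-2,6-dimethyloct-7-ene-1,2-diyl bis(triethylsilyl) ether
Product: 6 (2R,6S)-2,6-dimethyl-2-(triethylsilyloxy)oct-7-enal
Conditions: (COCl)2, DMSO, CH2Cl2, −78 → −30 °C; Et3N, −78 °C → rt
Reagents that add atoms: none
Why: Swern oxidation converts a primary triethylsilyl ether directly into the aldehyde while the tertiary silyl ether survives, so no separate deprotection is needed.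

Step 6
Reactants: 7 3-bromofuran-2(5H)-one
Product: 8 3-bromo-2-(triisopropylsilyloxy)furan
Conditions: i-Pr3SiOTf, Et3N, CH2Cl2, 0 °C → rt
Reagents that add atoms: triisopropylsilyl trifluoromethanesulfonate, CC(C)[Si](C(C)C)(C(C)C)OS(=O)(=O)C(F)(F)F
Why: O-silylation and γ-deprotonation of the butenolide give the aromatic 2-silyloxyfuran, a stable silyl dienol ether.

Step 7
Reactants: 6 (2R,6S)-2,6-dimethyl-2-(triethylsilyloxy)oct-7-enal; 8 3-bromo-2-(triisopropylsilyloxy)furan
Product: 9 (5R)-3-bromo-5-[(1S,2R,6S)-1-hydroxy-2,6-dimethyl-2-(triethylsilyloxy)oct-7-en-1-yl]furan-2(5H)-one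
Conditions: BF3·OEt2 (1.2 equiv), CH2Cl2, −78 °C; aq. NaHCO3
Reagents that add atoms: none
Why: Vinylogous Mukaiyama aldol at furan C5; Felkin–Anh (non-chelation) attack anti to the C–OSi bond sets C11 (S) relative to C10, and the usual threo preference of BF3-promoted silyloxyfuran additions sets C11a (R); minor isomers are removed by chromatography.

Step 8
Reactants: 9 (5R)-3-bromo-5-[(1S,2R,6S)-1-hydroxy-2,6-dimethyl-2-(triethylsilyloxy)oct-7-en-1-yl]furan-2(5H)-one
Product: 10 (1S,2R,6S)-1-[(2R)-4-bromo-5-oxo-2,5-dihydrofuran-2-yl]-2,6-dimethyl-2-(triethylsilyloxy)oct-7-en-1-yl 2-methylpropanoate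
Conditions: i-PrCOCl (3 equiv), pyridine, CH2Cl2, 0 °C → rt
Reagents that add atoms: 2-methylpropanoyl chloride, CC(C)C(=O)Cl
Why: Esterification of the only free hydroxyl under weakly basic conditions, which avoid epimerisation or β-elimination at the acidic butenolide γ-position.

Step 9
Reactants: 10 (1S,2R,6S)-1-[(2R)-4-bromo-5-oxo-2,5-dihydrofuran-2-yl]-2,6-dimethyl-2-(triethylsilyloxy)oct-7-en-1-yl 2-methylpropanoate
Product: 11 [(5R)-5-[(1S,2R,6S)-2,6-dimethyl-1-(2-methylpropanoyloxy)-2-(triethylsilyloxy)oct-7-en-1-yl]-2-oxo-2,5-dihydrofuran-3-yl]methyl 2,2-dimethylpropanoate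
Conditions: PivOCH2ZnI (2 equiv, from ICH2OPiv and Zn dust, THF), Pd(PPh3)4 (5 mol%), THF, 40 °C
Reagents that add atoms: (2,2-dimethylpropanoyloxy)methylzinc iodide, CC(C)(C)C(=O)OC[Zn]I (made in the flask from iodomethyl 2,2-dimethylpropanoate, CC(C)(C)C(=O)OCI, and Zn)
Why: Negishi coupling of the α-bromobutenolide with an (acyloxy)methylzinc reagent replaces Br by CH2OPiv under neutral conditions, installing the future exocyclic methylene carbon as an allylic ester.

Step 10
Reactants: 11 [(5R)-5-[(1S,2R,6S)-2,6-dimethyl-1-(2-methylpropanoyloxy)-2-(triethylsilyloxy)oct-7-en-1-yl]-2-oxo-2,5-dihydrofuran-3-yl]methyl 2,2-dimethylpropanoate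
Product: 12 [(5R)-5-[(1S,2R,6S)-7,8-dihydroxy-2,6-dimethyl-1-(2-methylpropanoyloxy)-2-(triethylsilyloxy)octyl]-2-oxo-2,5-dihydrofuran-3-yl]methyl 2,2-dimethylpropanoate (both C7 epimers)
Conditions: OsO4 (2 mol%), NMO (1.3 equiv), citric acid (0.75 equiv), t-BuOH/H2O, rt
Reagents that add atoms: N-methylmorpholine N-oxide, C[N+]1([O-])CCOCC1; water, O
Why: Upjohn dihydroxylation is selective for the terminal alkene over the electron-poor trisubstituted butenolide alkene; the new carbinol centre becomes a ketone in step 11, so its configuration does not matter.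

Step 11
Reactants: 12 [(5R)-5-[(1S,2R,6S)-7,8-dihydroxy-2,6-dimethyl-1-(2-methylpropanoyloxy)-2-(triethylsilyloxy)octyl]-2-oxo-2,5-dihydrofuran-3-yl]methyl 2,2-dimethylpropanoate
Product: 13 [(5R)-5-[(1S,2R,6S)-2,6-dimethyl-1-(2-methylpropanoyloxy)-7,8-dioxo-2-(triethylsilyloxy)octyl]-2-oxo-2,5-dihydrofuran-3-yl]methyl 2,2-dimethylpropanoate
Conditions: IBX (3 equiv), DMSO, rt
Reagents that add atoms: none
Why: IBX oxidation takes both hydroxyls of a 1,2-diol to the 1,2-dicarbonyl without C–C cleavage and, being neutral, does not epimerise C6 or touch the silyl ether and esters.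

Step 12
Reactants: 13 [(5R)-5-[(1S,2R,6S)-2,6-dimethyl-1-(2-methylpropanoyloxy)-7,8-dioxo-2-(triethylsilyloxy)octyl]-2-oxo-2,5-dihydrofuran-3-yl]methyl 2,2-dimethylpropanoate
Product: 16 (3aS,4S,6S,10R,11S,11aR)-4,10-dihydroxy-6,10-dimethyl-3-methylidene-2,5-dioxododecahydrocyclodeca[b]furan-11-yl 2-methylpropanoate (target), via allylindium iodide pivalate 14 (not isolated), via triethylsilyl ether 15 (not isolated)
Conditions: Pd(PPh3)4 (10 mol%), InI (2.5 equiv), THF, rt, slow addition of 13 (final 2 mM); then HF·pyridine, 0 °C → rt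
Reagents that add atoms: none
Why: Proposed new method: zerovalent palladium ionises the primary allylic pivalate to a π-allyl complex spanning the exocyclic CH2, C3 and the ring β-carbon C3a, and InI reduces it by reductive transmetalation to the σ-allylindium 14, in which the normally electrophilic butenolide β-carbon is the nucleophilic γ-terminus (a lactone homoenolate, d3, equivalent); this adds through a six-membered chair transition state to the aldehyde carbonyl of the 1,2-ketoaldehyde (the hindered ketone is left alone), anti to the C11a side chain (trans-fused lactone, C3a S), and the ring-locked E-type allyl geometry with an equatorial acyl group gives the anti C3a/C4 relationship (C4 S) while the double bond moves out to the α-methylene group; fluoride then cleaves the tertiary silyl ether; the closest known reactions are the Pd-catalysed, InI-mediated umpolung allylation of aldehydes with allylic esters, Barbier additions of 3-(bromomethyl)furan-2(5H)-ones to aldehydes giving β-substituted α-methylene lactones, and intramolecular Nozaki–Hiyama-type allylations used to close germacranolide rings.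

## Compound list

1 | (3S)-3,7-dimethylocta-1,6-diene [(S)-β-citronellene] | C=C[C@@H](C)CCC=C(C)C | starting material
2 | (2E,6S)-2,6-dimethylocta-2,7-dien-1-ol | C=C[C@@H](C)CC/C=C(\C)CO | intermediate
3 | [(2S,3S)-2-methyl-3-[(3S)-3-methylpent-4-en-1-yl]oxiran-2-yl]methanol | C=C[C@@H](C)CC[C@H]1[C@](C)(CO)O1 | intermediate
4 | (2R,6S)-2,6-dimethyloct-7-ene-1,2-diol | C=C[C@@H](C)CCC[C@@](C)(O)CO | intermediate
5 | (2R,6S)-2,6-dimethyloct-7-ene-1,2-diyl bis(triethylsilyl) ether | C=C[C@@H](C)CCC[C@@](C)(O[Si](CC)(CC)CC)CO[Si](CC)(CC)CC | intermediate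
6 | (2R,6S)-2,6-dimethyl-2-(triethylsilyloxy)oct-7-enal | C=C[C@@H](C)CCC[C@@](C)(O[Si](CC)(CC)CC)C=O | intermediate
7 | 3-bromofuran-2(5H)-one | O=C1OCC=C1Br | starting material
8 | 3-bromo-2-(triisopropylsilyloxy)furan | Brc1ccoc1O[Si](C(C)C)(C(C)C)C(C)C | intermediate
9 | (5R)-3-bromo-5-[(1S,2R,6S)-1-hydroxy-2,6-dimethyl-2-(triethylsilyloxy)oct-7-en-1-yl]furan-2(5H)-one | BrC1=C[C@@H](OC1=O)[C@H](O)[C@](C)(O[Si](CC)(CC)CC)CCC[C@H](C)C=C | intermediate
10 | (1S,2R,6S)-1-[(2R)-4-bromo-5-oxo-2,5-dihydrofuran-2-yl]-2,6-dimethyl-2-(triethylsilyloxy)oct-7-en-1-yl 2-methylpropanoate | BrC1=C[C@@H](OC1=O)[C@H](OC(=O)C(C)C)[C@](C)(O[Si](CC)(CC)CC)CCC[C@H](C)C=C | intermediate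
11 | [(5R)-5-[(1S,2R,6S)-2,6-dimethyl-1-(2-methylpropanoyloxy)-2-(triethylsilyloxy)oct-7-en-1-yl]-2-oxo-2,5-dihydrofuran-3-yl]methyl 2,2-dimethylpropanoate | CC(C)(C)C(=O)OCC1=C[C@@H](OC1=O)[C@H](OC(=O)C(C)C)[C@](C)(O[Si](CC)(CC)CC)CCC[C@H](C)C=C | intermediate
12 | [(5R)-5-[(1S,2R,6S)-7,8-dihydroxy-2,6-dimethyl-1-(2-methylpropanoyloxy)-2-(triethylsilyloxy)octyl]-2-oxo-2,5-dihydrofuran-3-yl]methyl 2,2-dimethylpropanoate (C7 epimers) | CC(C)(C)C(=O)OCC1=C[C@@H](OC1=O)[C@H](OC(=O)C(C)C)[C@](C)(O[Si](CC)(CC)CC)CCC[C@H](C)C(O)CO | intermediate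
13 | [(5R)-5-[(1S,2R,6S)-2,6-dimethyl-1-(2-methylpropanoyloxy)-7,8-dioxo-2-(triethylsilyloxy)octyl]-2-oxo-2,5-dihydrofuran-3-yl]methyl 2,2-dimethylpropanoate | CC(C)(C)C(=O)OCC1=C[C@@H](OC1=O)[C@H](OC(=O)C(C)C)[C@](C)(O[Si](CC)(CC)CC)CCC[C@H](C)C(=O)C=O | intermediate
14 | {[(5R)-5-[(1S,2R,6S)-2,6-dimethyl-1-(2-methylpropanoyloxy)-7,8-dioxo-2-(triethylsilyloxy)octyl]-2-oxo-2,5-dihydrofuran-3-yl]methyl}(iodo)indium 2,2-dimethylpropanoate | CC(C)(C)C(=O)O[In](I)CC1=C[C@@H](OC1=O)[C@H](OC(=O)C(C)C)[C@](C)(O[Si](CC)(CC)CC)CCC[C@H](C)C(=O)C=O | intermediate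
15 | (3aS,4S,6S,10R,11S,11aR)-4-hydroxy-6,10-dimethyl-3-methylidene-2,5-dioxo-10-(triethylsilyloxy)dodecahydrocyclodeca[b]furan-11-yl 2-methylpropanoate | C=C1C(=O)O[C@@H]2[C@@H]1[C@H](O)C(=O)[C@@H](C)CCC[C@@](C)(O[Si](CC)(CC)CC)[C@H]2OC(=O)C(C)C | intermediate
16 | (3aS,4S,6S,10R,11S,11aR)-4,10-dihydroxy-6,10-dimethyl-3-methylidene-2,5-dioxododecahydrocyclodeca[b]furan-11-yl 2-methylpropanoate | C=C1C(=O)O[C@@H]2[C@@H]1[C@H](O)C(=O)[C@@H](C)CCC[C@@](C)(O)[C@H]2OC(=O)C(C)C | target

## Step count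

Total steps: 12. Longest linear sequence: 11 (steps 1–5 and 7–12; step 6 is a one-step side branch).

## Steps most likely to fail, with fallbacks

**Step 12 (ring closure).** The cyclisation competes with oligomerisation, with attack through the CH2 terminus (twelve-membered ring) and with reduction of the 1,2-dicarbonyl. Chelation of indium by the keto group could also erode the C4 selectivity. The fallback replaces the reductively made allylmetal by a stable allylsilane and a Lewis-acid-activated carbonyl (intramolecular Hosomi–Sakurai reaction). It sets out from 10. Negishi coupling with Me3SiCH2ZnCl and Pd(PPh3)4 gives the (trimethylsilyl)methyl butenolide F1. OsO4/NMO gives its diol F2, and IBX in DMSO gives the silyl ketoaldehyde F3. MgBr2·OEt2 or SnCl4, which chelate the 1,2-dicarbonyl, in CH2Cl2 at −78 °C under high dilution then induce attack of the butenolide β-carbon on the aldehyde with loss of the trimethylsilyl group. This comes back to the route at 15, which is desilylated with HF·pyridine to 16 as in step 12.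

**Step 7 (vinylogous aldol).** The α-carbon of aldehyde 6 carries no hydrogen, so Felkin–Anh control must distinguish methyl from a CH2 chain and may be modest; the threo/erythro ratio is also uncertain with the bromofuran. The fallback sets C11 and C11a by reagent control and builds the butenolide by metathesis. It sets out from 6. Brown's [(Z)-3-(methoxymethoxy)allyl]bis(isopinocampheyl)borane (the enantiomer that gives the 3R,4S adduct), then H2O2/NaOH, gives the syn alkoxy alcohol F4. i-PrCOCl/pyridine gives the isobutyrate F5. ZnBr2/n-PrSH in CH2Cl2 removes the methoxymethyl group to give the allylic alcohol F6. Esterification with 2-[(2,2-dimethylpropanoyloxy)methyl]prop-2-enoic acid (EDC, catalytic DMAP) gives the acrylate F7. Ring-closing metathesis with second-generation Hoveyda–Grubbs catalyst in dilute toluene at 80 °C closes the butenolide and comes back to the route at 11, so steps 8 and 9 are not needed.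

**Step 9 (Negishi coupling).** The (acyloxy)methylzinc reagent may transmetalate slowly or decompose, and zerovalent palladium could in principle ionise the butenolide. The fallback brings in the carbon as a free hydroxymethyl group with a tin reagent and esterifies afterwards. It sets out from 10. Stille coupling with Bu3SnCH2OH and Pd(PPh3)4 in dioxane at 80 °C gives the hydroxymethyl butenolide F8. Pivaloyl chloride/pyridine at 0 °C then comes back to the route at 11.

## Further compounds

F1 | step 12 | (1S,2R,6S)-2,6-dimethyl-1-[(2R)-5-oxo-4-[(trimethylsilyl)methyl]-2,5-dihydrofuran-2-yl]-2-(triethylsilyloxy)oct-7-en-1-yl 2-methylpropanoate | C[Si](C)(C)CC1=C[C@@H](OC1=O)[C@H](OC(=O)C(C)C)[C@](C)(O[Si](CC)(CC)CC)CCC[C@H](C)C=C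
F2 | step 12 | (1S,2R,6S)-7,8-dihydroxy-2,6-dimethyl-1-[(2R)-5-oxo-4-[(trimethylsilyl)methyl]-2,5-dihydrofuran-2-yl]-2-(triethylsilyloxy)octyl 2-methylpropanoate | C[Si](C)(C)CC1=C[C@@H](OC1=O)[C@H](OC(=O)C(C)C)[C@](C)(O[Si](CC)(CC)CC)CCC[C@H](C)C(O)CO
F3 | step 12 | (1S,2R,6S)-2,6-dimethyl-7,8-dioxo-1-[(2R)-5-oxo-4-[(trimethylsilyl)methyl]-2,5-dihydrofuran-2-yl]-2-(triethylsilyloxy)octyl 2-methylpropanoate | C[Si](C)(C)CC1=C[C@@H](OC1=O)[C@H](OC(=O)C(C)C)[C@](C)(O[Si](CC)(CC)CC)CCC[C@H](C)C(=O)C=O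
F4 | step 7 | (3R,4S,5R,9S)-3-(methoxymethoxy)-5,9-dimethyl-5-(triethylsilyloxy)undeca-1,10-dien-4-ol | C=C[C@@H](OCOC)[C@H](O)[C@](C)(O[Si](CC)(CC)CC)CCC[C@H](C)C=C
F5 | step 7 | (3R,4S,5R,9S)-3-(methoxymethoxy)-5,9-dimethyl-5-(triethylsilyloxy)undeca-1,10-dien-4-yl 2-methylpropanoate | C=C[C@@H](OCOC)[C@H](OC(=O)C(C)C)[C@](C)(O[Si](CC)(CC)CC)CCC[C@H](C)C=C
F6 | step 7 | (3R,4S,5R,9S)-3-hydroxy-5,9-dimethyl-5-(triethylsilyloxy)undeca-1,10-dien-4-yl 2-methylpropanoate | C=C[C@@H](O)[C@H](OC(=O)C(C)C)[C@](C)(O[Si](CC)(CC)CC)CCC[C@H](C)C=C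
F7 | step 7 | (3R,4S,5R,9S)-5,9-dimethyl-4-(2-methylpropanoyloxy)-5-(triethylsilyloxy)undeca-1,10-dien-3-yl 2-[(2,2-dimethylpropanoyloxy)methyl]prop-2-enoate | C=C[C@@H](OC(=O)C(=C)COC(=O)C(C)(C)C)[C@H](OC(=O)C(C)C)[C@](C)(O[Si](CC)(CC)CC)CCC[C@H](C)C=C
F8 | step 9 | (1S,2R,6S)-1-[(2R)-4-(hydroxymethyl)-5-oxo-2,5-dihydrofuran-2-yl]-2,6-dimethyl-2-(triethylsilyloxy)oct-7-en-1-yl 2-methylpropanoate | OCC1=C[C@@H](OC1=O)[C@H](OC(=O)C(C)C)[C@](C)(O[Si](CC)(CC)CC)CCC[C@H](C)C=C
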